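**Strategy.** Everything rests on disconnecting the 2,2‑dimethyl‑2H‑pyran ring fused to ring A (O7–C7/C8 of the chromone) across its aryl–CH bond (C8–C4″) and its CH–CMe2 bond (C3″–C2″), leaving the O7–CMe2 bond intact. In the forward sense an O‑aryl oxocarbenium ion, generated from a 7‑isopropenyl ether of a 5‑hydroxy‑3‑iodo‑6‑methyl‑2‑(methylsulfanyl)chromone, takes up ethyl vinyl ether in a formal [4+2] (oxa‑Povarov) annulation and loses ethanol. The C6 methyl group leaves C8 as the only free ring‑A carbon, so the pyran can only form angularly. The 2‑methylsulfanyl group later lets the 2′‑hydroxyl close the furan ring without an oxidant.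

Key step: step 7

Remark: the target has no stereocentre; the one stereocentre that appears on the way (C10 of intermediate 11) is racemic and is destroyed in the same step.

**Step 1**
Reactants: 1 2,6-dimethoxytoluene
Product: 3 3,5-dimethoxy-4-methylphenol, via arylboronate 2 (not isolated)
Conditions: [Ir(OMe)(cod)]2 (1.5 mol %), dtbpy (3 mol %), B2pin2 (1.0 equiv), THF, 80 °C; then Oxone (2KHSO5·KHSO4·K2SO4), acetone–H2O, 23 °C
Reagents that add atoms: Oxone, active component potassium peroxymonosulfate, [K+].[O-]S(=O)(=O)OO (oxygen of 3); bis(pinacolato)diboron, CC1(C)OB(OC1(C)C)B1OC(C)(C)C(C)(C)O1 (boryl group of 2 only)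
Why: Iridium-catalysed C–H borylation is sterically controlled and reaches only C4 of 1, the one ring C–H without an ortho substituent, and Oxone oxidises the aryl boronate to the phenol in the same pot (one-pot C–H borylation/oxidation).

**Step 2**
Reactants: 3 3,5-dimethoxy-4-methylphenol
Product: 4 1-(6-hydroxy-2,4-dimethoxy-3-methylphenyl)ethan-1-one
Conditions: AcOH (3 equiv), BF3·OEt2 (neat), 90 °C; aqueous work-up
Reagents that add atoms: acetic acid, CC(=O)O
Why: Nencki-type Friedel–Crafts acylation goes ortho to the hydroxyl because the para position carries the methyl group, and the two ortho positions are equivalent by symmetry, so a single ketone results in which the free hydroxyl is flanked by the acyl group and H.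

**Step 3**
Reactants: 4 1-(6-hydroxy-2,4-dimethoxy-3-methylphenyl)ethan-1-one
Product: 6 5,7-dimethoxy-6-methyl-2-(methylsulfanyl)-4H-chromen-4-one, via ketene dithioacetal 5 (not isolated)
Conditions: NaH (3.2 equiv), CS2 (1.5 equiv), THF, 0 → 23 °C; MeI (2.1 equiv), 0 → 65 °C
Reagents that add atoms: carbon disulfide, S=C=S; iodomethane, CI
Why: The ketone enolate adds to CS2, double S-methylation gives the α-oxo ketene dithioacetal, and the neighbouring phenoxide displaces one methylsulfanyl group by intramolecular addition–elimination (6-endo-trig), a known route to 2-(methylsulfanyl)chromones in which the single free hydroxyl fixes O1 next to C8–H and so places the methyl group at C6.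

**Step 4**
Reactants: 6 5,7-dimethoxy-6-methyl-2-(methylsulfanyl)-4H-chromen-4-one
Product: 7 3-iodo-5,7-dimethoxy-6-methyl-2-(methylsulfanyl)-4H-chromen-4-one
Conditions: NIS (1.05 equiv), MeCN, 0 → 23 °C, dark
Reagents that add atoms: N-iodosuccinimide, O=C1CCC(=O)N1I
Why: Electrophilic iodination should occur at C3, the α-carbon of the push–pull ketene O,S-acetal, which is expected to be more nucleophilic than ring-A carbon C8, the latter being deactivated by the carbonyl group and shielded by the in-plane 7-methoxy group.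

**Step 5**
Reactants: 7 3-iodo-5,7-dimethoxy-6-methyl-2-(methylsulfanyl)-4H-chromen-4-one
Product: 8 5,7-dihydroxy-3-iodo-6-methyl-2-(methylsulfanyl)-4H-chromen-4-one
Conditions: BBr3 (5 equiv), CH2Cl2, −78 → 23 °C; MeOH/H2O quench
Reagents that add atoms: none
Why: BBr3 cleaves both aryl methyl ethers (Lewis acid ether cleavage), the peri 5-OMe first through chelation to C4=O, while the vinyl iodide and the S-methyl group should survive under anhydrous conditions; the ring is already closed, so the 6-methyl pattern cannot scramble.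

**Step 6**
Reactants: 8 5,7-dihydroxy-3-iodo-6-methyl-2-(methylsulfanyl)-4H-chromen-4-one
Product: 9 5-hydroxy-3-iodo-6-methyl-2-(methylsulfanyl)-7-(prop-1-en-2-yloxy)-4H-chromen-4-one
Conditions: isopropenylboronic acid pinacol ester (2 equiv), Cu(OAc)2 (20 mol %), pyridine, 4 Å MS, O2 (1 atm), CH2Cl2, 23 °C
Reagents that add atoms: 2-isopropenyl-4,4,5,5-tetramethyl-1,3,2-dioxaborolane, CC(=C)B1OC(C)(C)C(C)(C)O1
Why: Chan–Lam oxidative coupling of an alkenylboronate takes place at the acidic, unchelated 7-OH, whereas the 5-OH is locked in a hydrogen bond to C4=O and the vinyl iodide is inert to the copper catalyst at room temperature.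

**Step 7**
Reactants: 9 5-hydroxy-3-iodo-6-methyl-2-(methylsulfanyl)-7-(prop-1-en-2-yloxy)-4H-chromen-4-one
Product: 12 5-hydroxy-3-iodo-6,8,8-trimethyl-2-(methylsulfanyl)-4H,8H-pyrano[2,3-f]chromen-4-one, via chloro ether 10 (not isolated), via ethoxychroman 11 (not isolated)
Conditions: HCl (1.0 equiv, 4 M in dioxane), CH2Cl2, −78 °C; then SnCl4 (30 mol %), ethyl vinyl ether (1.5 equiv, added over 1 h), −78 → 23 °C; Et3N quench
Reagents that add atoms: ethyl vinyl ether, C=COCC (supplies C9 and C10; its ethoxy group is in 11 only); hydrogen chloride, Cl (chlorine in 10 only)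
Why: HCl adds to the isopropenyl ether to give tertiary α-chloro ether 10, which SnCl4 ionises to the O-aryl oxocarbenium ion (a cationic 2-oxadiene, C8=C7–O+=CMe2); the CH2 carbon of ethyl vinyl ether attacks the carbenium carbon (Prins-type, forming the CH–CMe2 bond C9–C8 of the product), and the resulting ethoxy-oxocarbenium ion is captured by chromone C8 (Friedel–Crafts, forming the aryl–CH bond C10–C10a), after which acid-induced E1 loss of ethanol from benzylic ether 11 gives the 2H-pyran. The closest known reaction type is the oxa-Povarov reaction, the formal inverse-electron-demand [4+2] of aryl oxocarbenium ions with alkenes to chromans, applied here to a ketone-derived ion and an enol ether so that the adduct can eliminate to the chromene. The pyran ring closes by 6-exo-trig attack of the arene on the oxocarbenium carbon. No stereocentre remains, since C10 of 11 is formed racemic and becomes sp2 on elimination. Orientation follows from polarity (the nucleophilic CH2 of the enol ether goes to the CMe2 cation, the alkoxy-stabilised carbon to the arene), and site selectivity is secured by the substrate because C6 carries the methyl group, C8 is the only free ring-A carbon ortho to O7, and the chelated 5-OH bears no ketal. The step also needs cyclisation to outrun further vinyl ether addition, which the slow addition and the triply oxygen-activated C8 position should secure.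

**Step 8**
Reactants: 13 benzene-1,2,4-triol
Product: 14 1,2,4-tris(methoxymethoxy)benzene
Conditions: NaH (3.6 equiv), MOMCl (3.6 equiv), DMF, 0 → 23 °C, argon
Reagents that add atoms: chloromethyl methyl ether, COCCl
Why: Williamson-type O-alkylation of the three phenoxides protects the air-sensitive triol and installs the ortho-directing groups for the next step.

**Step 9**
Reactants: 14 1,2,4-tris(methoxymethoxy)benzene
Product: 16 1,2,4-tris(methoxymethoxy)-3-(3-methylbut-2-en-1-yl)benzene, via aryllithium 15 (not isolated)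
Conditions: n-BuLi (1.15 equiv), THF, −78 → 0 °C; CuBr·SMe2 (10 mol %), prenyl bromide (1.3 equiv), −78 → 23 °C
Reagents that add atoms: 1-bromo-3-methylbut-2-ene, CC(C)=CCBr; n-butyllithium, [Li]CCCC (lithium in 15 only)
Why: Directed ortho-metalation occurs at C3, the only position flanked by two MOM ethers, and the aryllithium is alkylated at the primary carbon of prenyl bromide under copper catalysis (SN2).

**Step 10**
Reactants: 16 1,2,4-tris(methoxymethoxy)-3-(3-methylbut-2-en-1-yl)benzene
Product: 17 1-bromo-2,4,5-tris(methoxymethoxy)-3-(3-methylbut-2-en-1-yl)benzene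
Conditions: NBS (1.02 equiv), DMF, −20 °C, dark
Reagents that add atoms: N-bromosuccinimide, O=C1CCC(=O)N1Br
Why: Electrophilic aromatic bromination goes to C5 of 16, which is ortho to one MOM ether and para to another (C6 has one ortho ether only), and the very electron-rich arene should react faster than the trisubstituted alkene at low temperature.

**Step 11**
Reactants: 17 1-bromo-2,4,5-tris(methoxymethoxy)-3-(3-methylbut-2-en-1-yl)benzene; 12 5-hydroxy-3-iodo-6,8,8-trimethyl-2-(methylsulfanyl)-4H,8H-pyrano[2,3-f]chromen-4-one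
Product: 20 5-hydroxy-6,8,8-trimethyl-2-(methylsulfanyl)-3-[2,4,5-tris(methoxymethoxy)-3-(3-methylbut-2-en-1-yl)phenyl]-4H,8H-pyrano[2,3-f]chromen-4-one, via aryllithium 18 (not isolated), via lithium triisopropyl borate 19 (not isolated)
Conditions: 17, n-BuLi (1.05 equiv), THF, −78 °C; B(OiPr)3 (1.2 equiv), −78 → 23 °C; then 12 (0.8 equiv), Pd(OAc)2 (5 mol %), SPhos (10 mol %), aq. K3PO4, THF, 45 °C
Reagents that add atoms: n-butyllithium, [Li]CCCC (lithium in 18 and 19 only); triisopropyl borate, CC(C)OB(OC(C)C)OC(C)C (boron in 19 only)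
Why: Bromine–lithium exchange and borate trapping give an ate complex that is used directly in a Suzuki–Miyaura coupling with vinyl iodide 12, where it resists protodeboronation, the bulky biaryl phosphine copes with the congested C3–C1′ bond, and the C2–S bond is untouched in the absence of a copper carboxylate.

**Step 12**
Reactants: 20 5-hydroxy-6,8,8-trimethyl-2-(methylsulfanyl)-3-[2,4,5-tris(methoxymethoxy)-3-(3-methylbut-2-en-1-yl)phenyl]-4H,8H-pyrano[2,3-f]chromen-4-one
Product: 22 triquetrumone A, via triol 21 (not isolated)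
Conditions: HCl (3 M in MeOH), THF, 40 °C; concentrate; then K2CO3, degassed DMF, 50 °C; aq. NH4Cl work-up
Reagents that add atoms: none
Why: Acidic methanolysis removes the three MOM acetals, and on basification the 2′-phenoxide, the only hydroxyl within reach of C2, displaces methanethiolate by intramolecular addition–elimination at the β-carbon of the chromone (nucleophilic vinylic substitution, formally 5-endo-trig as in the established closures of 2′-hydroxyisoflavones to coumaronochromones), closing the furan ring without any oxidant and so sparing the prenyl group, the chromene and the catechol.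

**Compound list**
1 | 2,6-dimethoxytoluene | COc1cccc(OC)c1C | starting material
2 | 2-(3,5-dimethoxy-4-methylphenyl)-4,4,5,5-tetramethyl-1,3,2-dioxaborolane | COc1cc(B2OC(C)(C)C(C)(C)O2)cc(OC)c1C | intermediate (not isolated)
3 | 3,5-dimethoxy-4-methylphenol | COc1cc(O)cc(OC)c1C | intermediate
4 | 1-(6-hydroxy-2,4-dimethoxy-3-methylphenyl)ethan-1-one | CC(=O)c1c(O)cc(OC)c(C)c1OC | intermediate
5 | 1-(6-hydroxy-2,4-dimethoxy-3-methylphenyl)-3,3-bis(methylsulfanyl)prop-2-en-1-one | CSC(SC)=CC(=O)c1c(O)cc(OC)c(C)c1OC | intermediate (not isolated)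
6 | 5,7-dimethoxy-6-methyl-2-(methylsulfanyl)-4H-chromen-4-one | CSc1cc(=O)c2c(OC)c(C)c(OC)cc2o1 | intermediate
7 | 3-iodo-5,7-dimethoxy-6-methyl-2-(methylsulfanyl)-4H-chromen-4-one | CSc1oc2cc(OC)c(C)c(OC)c2c(=O)c1I | intermediate
8 | 5,7-dihydroxy-3-iodo-6-methyl-2-(methylsulfanyl)-4H-chromen-4-one | CSc1oc2cc(O)c(C)c(O)c2c(=O)c1I | intermediate
9 | 5-hydroxy-3-iodo-6-methyl-2-(methylsulfanyl)-7-(prop-1-en-2-yloxy)-4H-chromen-4-one | CSc1oc2cc(OC(C)=C)c(C)c(O)c2c(=O)c1I | intermediate
10 | 7-[(2-chloropropan-2-yl)oxy]-5-hydroxy-3-iodo-6-methyl-2-(methylsulfanyl)-4H-chromen-4-one | CSc1oc2cc(OC(C)(C)Cl)c(C)c(O)c2c(=O)c1I | intermediate (not isolated)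
11 | rac-10-ethoxy-5-hydroxy-3-iodo-6,8,8-trimethyl-2-(methylsulfanyl)-9,10-dihydro-4H,8H-pyrano[2,3-f]chromen-4-one | CCOC1CC(C)(C)Oc2c(C)c(O)c3c(=O)c(I)c(SC)oc3c21 | intermediate (not isolated, racemic)
12 | 5-hydroxy-3-iodo-6,8,8-trimethyl-2-(methylsulfanyl)-4H,8H-pyrano[2,3-f]chromen-4-one | CSc1oc2c(c(=O)c1I)c(O)c(C)c1OC(C)(C)C=Cc12 | intermediate
13 | benzene-1,2,4-triol | Oc1ccc(O)c(O)c1 | starting material
14 | 1,2,4-tris(methoxymethoxy)benzene | COCOc1ccc(OCOC)c(OCOC)c1 | intermediate
15 | [2,3,6-tris(methoxymethoxy)phenyl]lithium | [Li]c1c(OCOC)ccc(OCOC)c1OCOC | intermediate (not isolated)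
16 | 1,2,4-tris(methoxymethoxy)-3-(3-methylbut-2-en-1-yl)benzene | CC(C)=CCc1c(OCOC)ccc(OCOC)c1OCOC | intermediate
17 | 1-bromo-2,4,5-tris(methoxymethoxy)-3-(3-methylbut-2-en-1-yl)benzene | CC(C)=CCc1c(OCOC)c(Br)cc(OCOC)c1OCOC | intermediate
18 | [2,4,5-tris(methoxymethoxy)-3-(3-methylbut-2-en-1-yl)phenyl]lithium | [Li]c1cc(OCOC)c(OCOC)c(CC=C(C)C)c1OCOC | intermediate (not isolated)
19 | lithium triisopropoxy[2,4,5-tris(methoxymethoxy)-3-(3-methylbut-2-en-1-yl)phenyl]borate | [Li+].CC(C)O[B-](OC(C)C)(OC(C)C)c1cc(OCOC)c(OCOC)c(CC=C(C)C)c1OCOC | intermediate (not isolated)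
20 | 5-hydroxy-6,8,8-trimethyl-2-(methylsulfanyl)-3-[2,4,5-tris(methoxymethoxy)-3-(3-methylbut-2-en-1-yl)phenyl]-4H,8H-pyrano[2,3-f]chromen-4-one | CSc1oc2c(c(=O)c1-c1cc(OCOC)c(OCOC)c(CC=C(C)C)c1OCOC)c(O)c(C)c1OC(C)(C)C=Cc12 | intermediate
21 | 5-hydroxy-6,8,8-trimethyl-2-(methylsulfanyl)-3-[2,4,5-trihydroxy-3-(3-methylbut-2-en-1-yl)phenyl]-4H,8H-pyrano[2,3-f]chromen-4-one | CSc1oc2c(c(=O)c1-c1cc(O)c(O)c(CC=C(C)C)c1O)c(O)c(C)c1OC(C)(C)C=Cc12 | intermediate (not isolated)
22 | triquetrumone A | CC(C)=CCc1c(O)c(O)cc2c1oc1oc3c4c(c(C)c(O)c3c(=O)c12)OC(C)(C)C=C4 | target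

**Step count and risks**
Total steps: 12. Longest linear sequence: 9 steps (steps 1–7, 11 and 12); steps 8–10 form the ring-B branch.

Step 7 is the step most likely to fail. Cationic oligomerisation of the vinyl ether, or loss of the aryloxy group from the ketal-type intermediates, may outrun the Friedel–Crafts closure, and the acid may also degrade the chromene once it has formed. The fallback leaves the oxocarbenium approach altogether and sets out from diol 8, so it also replaces step 6. Diol 8 would be condensed with 3-methylbut-2-enal in the presence of PhB(OH)2 and AcOH in refluxing toluene; ortho C-alkylation at C8, dehydration to the ortho-quinone methide and oxa-6π electrocyclisation would give 12 directly, where the route is rejoined. C6 is blocked, so only the angular pyran can form. This fallback makes no new compound (F0).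

Step 4 is the second risk. Iodination may take place at ring-A carbon C8, or at both C8 and C3, instead of at C3 alone. The fallback postpones the halogenation until C8 is part of the pyran ring and sets out from 6. BBr3 demethylation would give 5,7-dihydroxy-6-methyl-2-(methylsulfanyl)-4H-chromen-4-one F1, and Chan–Lam isopropenylation would give 5-hydroxy-6-methyl-2-(methylsulfanyl)-7-(prop-1-en-2-yloxy)-4H-chromen-4-one F2. The HCl/SnCl4/ethyl vinyl ether annulation would then pass through 7-[(2-chloropropan-2-yl)oxy]-5-hydroxy-6-methyl-2-(methylsulfanyl)-4H-chromen-4-one F3 and rac-10-ethoxy-5-hydroxy-6,8,8-trimethyl-2-(methylsulfanyl)-9,10-dihydro-4H,8H-pyrano[2,3-f]chromen-4-one F4, neither isolated, to 5-hydroxy-6,8,8-trimethyl-2-(methylsulfanyl)-4H,8H-pyrano[2,3-f]chromen-4-one F5. Iodination of F5 with NIS can then only occur at C3 and returns to 12.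

Step 11 is the third risk. Protodeboronation of the electron-rich ortho-alkoxy aryl borate and slow transmetalation at the congested C3 position may leave the iodide unconsumed. The fallback changes the organometallic partner from boron to zinc and sets out from 17. Bromine–lithium exchange to 18 and transmetalation with ZnCl2 would give chlorido[2,4,5-tris(methoxymethoxy)-3-(3-methylbut-2-en-1-yl)phenyl]zinc F6. Negishi coupling of F6 with the sodium phenoxide of 12 (NaH) under Pd(OAc)2/SPhos in THF at 50 °C would return to 20.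

**Further compounds**
F0 | step 7 | none | none
F1 | step 4 | 5,7-dihydroxy-6-methyl-2-(methylsulfanyl)-4H-chromen-4-one | CSc1cc(=O)c2c(O)c(C)c(O)cc2o1
F2 | step 4 | 5-hydroxy-6-methyl-2-(methylsulfanyl)-7-(prop-1-en-2-yloxy)-4H-chromen-4-one | CSc1cc(=O)c2c(O)c(C)c(OC(C)=C)cc2o1
F3 | step 4 | 7-[(2-chloropropan-2-yl)oxy]-5-hydroxy-6-methyl-2-(methylsulfanyl)-4H-chromen-4-one | CSc1cc(=O)c2c(O)c(C)c(OC(C)(C)Cl)cc2o1
F4 | step 4 | rac-10-ethoxy-5-hydroxy-6,8,8-trimethyl-2-(methylsulfanyl)-9,10-dihydro-4H,8H-pyrano[2,3-f]chromen-4-one | CCOC1CC(C)(C)Oc2c(C)c(O)c3c(=O)cc(SC)oc3c21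
F5 | step 4 | 5-hydroxy-6,8,8-trimethyl-2-(methylsulfanyl)-4H,8H-pyrano[2,3-f]chromen-4-one | CSc1cc(=O)c2c(O)c(C)c3OC(C)(C)C=Cc3c2o1
F6 | step 11 | chlorido[2,4,5-tris(methoxymethoxy)-3-(3-methylbut-2-en-1-yl)phenyl]zinc | COCOc1cc([Zn]Cl)c(OCOC)c(CC=C(C)C)c1OCOC
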